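## Retrosynthetic overview

1. The last C–C bond is C11–C12: a Stille coupling of East vinyl iodide 22 (C1–C11) with dienyl-lactone stannane 40 (C12–C24), followed only by global desilylation.
2. Stannane 40 comes from a Stille coupling at C17–C18 of lactone stannane 32 with (Z)-iodide 38, then hydrostannation of the terminal alkyne.
3. Ring A (the dihydropyranone, the only ring) is closed early, inside 32, by anti-crotylation, acryloylation and ring-closing metathesis.
4. In East fragment 22, C6/C7 come from an anti-aldol, C8–C9 from a new iridium-catalysed C–H (hydroxymethyl)propargylation (sets C9), and C3–C4 from hydroboration/B-alkyl Suzuki coupling (sets C5).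
5. Middle fragment 38 comes from (R)-3-bromo-2-methylpropan-1-ol by acetylide alkylation and Stork–Zhao olefination.

Assumption: the SMILES is taken literally, i.e. (2E,5R,6R,7R,9S,10E,12E,15S,16Z,18E) with a trans lactone; atoms are numbered C1 (acid) to C24 (lactone carbonyl); the recoverable oxazolidinone is used as a chiral auxiliary reagent.

## Route

**East fragment (C1–C11)**

Step 1
Reactants: 1 propanoyl chloride
Product: 2 (S)-4-benzyl-3-propanoyl-1,3-oxazolidin-2-one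
Conditions: (S)-4-benzyl-1,3-oxazolidin-2-one, n-BuLi, THF, −78 °C; then 1, −78 → 0 °C
Reagents that add atoms: (S)-4-benzyl-1,3-oxazolidin-2-one, O=C1N[C@@H](Cc2ccccc2)CO1
Why: N-acylation of the lithiated auxiliary (imide formation); no stereocentre is formed.

Step 2
Reactants: 2 (S)-4-benzyl-3-propanoyl-1,3-oxazolidin-2-one; 3 methacrolein
Product: 5 (S)-4-benzyl-3-[(2R,3S)-3-hydroxy-2,4-dimethylpent-4-enoyl]-1,3-oxazolidin-2-one, via O-trimethylsilyl aldol adduct 4 (not isolated)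
Conditions: MgCl2 (20 mol %), Et3N, Me3SiCl, EtOAc, 23 °C; then CF3CO2H, MeOH
Reagents that add atoms: none
Why: Evans MgCl2-catalysed direct anti-aldol reaction: the chelated (Z)-magnesium enolate is attacked by the non-enolisable enal on the face anti to the benzyl group, setting C7 and, anti to it, C6; the silyl ether that turns the catalyst over is cleaved on work-up.

Step 3
Reactants: 5 (S)-4-benzyl-3-[(2R,3S)-3-hydroxy-2,4-dimethylpent-4-enoyl]-1,3-oxazolidin-2-one
Product: 6 (S)-4-benzyl-3-[(2R,3S)-3-[(tert-butyldimethylsilyl)oxy]-2,4-dimethylpent-4-enoyl]-1,3-oxazolidin-2-one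
Conditions: TBSOTf, 2,6-lutidine, CH2Cl2, −78 → 0 °C
Reagents that add atoms: tert-butyldimethylsilyl trifluoromethanesulfonate, CC(C)(C)[Si](C)(C)OS(=O)(=O)C(F)(F)F
Why: Silyl ether protection of the hindered secondary C6 hydroxyl, which stays masked until the last step.

Step 4
Reactants: 6 (S)-4-benzyl-3-[(2R,3S)-3-[(tert-butyldimethylsilyl)oxy]-2,4-dimethylpent-4-enoyl]-1,3-oxazolidin-2-one
Product: 7 (2S,3S)-3-[(tert-butyldimethylsilyl)oxy]-2,4-dimethylpent-4-en-1-ol
Conditions: LiBH4, MeOH (1.1 equiv), THF, 0 °C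
Reagents that add atoms: none
Why: Reductive cleavage of the N-acyl oxazolidinone gives the C8 primary alcohol without touching C7; the auxiliary is recovered.

Step 5
Reactants: 8 glycolaldehyde dimer (1,4-dioxane-2,5-diol); 9 prop-1-yn-1-ylmagnesium bromide
Product: 10 rac-pent-3-yne-1,2-diol
Conditions: 9 (4.4 equiv per dimer), THF, 0 °C → rt; aq. NH4Cl
Reagents that add atoms: none
Why: Grignard 1,2-addition to the monomeric hydroxy aldehyde released from the dimer; the carbinol is deliberately racemic because step 7 is stereoconvergent.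

Step 6
Reactants: 10 rac-pent-3-yne-1,2-diol
Product: 11 rac-4-(prop-1-yn-1-yl)-1,3-dioxolan-2-one
Conditions: 1,1'-carbonyldiimidazole, CH2Cl2, rt
Reagents that add atoms: 1,1'-carbonyldiimidazole, O=C(n1ccnc1)n1ccnc1
Why: Cyclic carbonate formation from the 1,2-diol (carbonylation).

Step 7
Reactants: 7 (2S,3S)-3-[(tert-butyldimethylsilyl)oxy]-2,4-dimethylpent-4-en-1-ol; 11 rac-4-(prop-1-yn-1-yl)-1,3-dioxolan-2-one
Product: 13 (2S,3R,4S,5S)-5-[(tert-butyldimethylsilyl)oxy]-4,6-dimethyl-2-(prop-1-yn-1-yl)hept-6-ene-1,3-diol, via aldehyde 12 (not isolated)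
Conditions: [Ir(cod)Cl]2 (2.5 mol %), (R)-SEGPHOS (5 mol %), 4-cyano-3-nitrobenzoic acid (10 mol %), Cs2CO3 (20 mol %), 11 (2 equiv), THF, 60 °C
Reagents that add atoms: none
Why: Proposed new method: a redox-neutral iridium-catalysed C–H (hydroxymethyl)propargylation in which the cyclometalated iridium C,O-benzoate dehydrogenates 7 to aldehyde 12, the resulting monovalent iridium species opens racemic carbonate 11 by anti-SN2′ oxidative addition with loss of CO2, and the rapidly equilibrating allenyl/propargyl trivalent-iridium alkoxide adds to 12 through a closed chair-like SE2′ transition state under ligand control, forming C8–C9 and setting C9 (S) from either enantiomer of 11 (the anti C8 carbinol is oxidised later and its configuration is immaterial, and the (R)/(S) sense of the ligand is assigned by analogy and must be confirmed on the first run); the closest known reaction types are the iridium-catalysed transfer-hydrogenative anti-(hydroxymethyl)allylation of alcohols with unsaturated cyclic carbonates and the iridium-catalysed propargylation with propargyl chlorides, neither shown for an α-branched propargylic carbonate.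

Step 8
Reactants: 13 (2S,3R,4S,5S)-5-[(tert-butyldimethylsilyl)oxy]-4,6-dimethyl-2-(prop-1-yn-1-yl)hept-6-ene-1,3-diol
Product: 14 (2S,3R,4S,5S)-1,5-bis[(tert-butyldimethylsilyl)oxy]-4,6-dimethyl-2-(prop-1-yn-1-yl)hept-6-en-3-ol
Conditions: TBSCl (1.05 equiv), imidazole, CH2Cl2, 0 °C
Reagents that add atoms: tert-butyldimethylsilyl chloride, CC(C)(C)[Si](C)(C)Cl
Why: Selective silylation of the primary hydroxyl over the secondary C8 hydroxyl, which is flanked by two branched carbons.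

Step 9
Reactants: 15 methyl acetoacetate
Product: 16 methyl (2E)-3-{[(trifluoromethyl)sulfonyl]oxy}but-2-enoate
Conditions: aq. Me4NOH, hexanes, 5 °C; then Tf2O
Reagents that add atoms: trifluoromethanesulfonic anhydride, O=S(=O)(OS(=O)(=O)C(F)(F)F)C(F)(F)F
Why: Stereoselective enol triflation: the non-chelated tetramethylammonium enolate gives the (E)-triflate, which fixes the later C2=C3 geometry.

Step 10
Reactants: 14 (2S,3R,4S,5S)-1,5-bis[(tert-butyldimethylsilyl)oxy]-4,6-dimethyl-2-(prop-1-yn-1-yl)hept-6-en-3-ol; 16 methyl (2E)-3-{[(trifluoromethyl)sulfonyl]oxy}but-2-enoate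
Product: 18 methyl (2E,5R,6R,7S,8R,9S)-6-[(tert-butyldimethylsilyl)oxy]-9-{[(tert-butyldimethylsilyl)oxy]methyl}-8-hydroxy-3,5,7-trimethyldodec-2-en-10-ynoate, via alkylborane 17 (not isolated)
Conditions: 9-BBN-H (1.6 equiv), THF, 0 °C → rt; then 16, PdCl2(dppf) (5 mol %), AsPh3 (5 mol %), aq. K3PO4, DMF, rt
Reagents that add atoms: none
Why: Substrate-controlled hydroboration followed by B-alkyl Suzuki–Miyaura coupling: 9-BBN adds to the 1,1-disubstituted alkene anti to the C7 chain with the C6–H eclipsing the alkene, which sets C5 anti to the C6 oxygen, and the zerovalent-palladium coupling with the enol triflate goes with retention to the (2E)-enoate, while the hindered internal alkyne reacts far more slowly with 9-BBN.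

Step 11
Reactants: 18 methyl (2E,5R,6R,7S,8R,9S)-6-[(tert-butyldimethylsilyl)oxy]-9-{[(tert-butyldimethylsilyl)oxy]methyl}-8-hydroxy-3,5,7-trimethyldodec-2-en-10-ynoate
Product: 20 methyl (2E,5R,6R,7S,8R,9S,10E)-6-[(tert-butyldimethylsilyl)oxy]-9-{[(tert-butyldimethylsilyl)oxy]methyl}-8-hydroxy-11-iodo-3,5,7-trimethyldodeca-2,10-dienoate, via alkenyl-Zr(Cl)Cp2 species 19 (not isolated)
Conditions: Cp2Zr(H)Cl (3.2 equiv), THF, rt → 40 °C; then I2, 0 °C
Reagents that add atoms: iodine, II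
Why: Hydrozirconation–iodination: syn addition of Zr–H places zirconium on the less hindered, methyl-bearing alkyne carbon and iodinolysis with retention gives the (E)-iodide, the conjugated methyl ester being reduced much more slowly than the alkyne reacts and the free hydroxyl only forming its zirconium alkoxide.

Step 12
Reactants: 20 methyl (2E,5R,6R,7S,8R,9S,10E)-6-[(tert-butyldimethylsilyl)oxy]-9-{[(tert-butyldimethylsilyl)oxy]methyl}-8-hydroxy-11-iodo-3,5,7-trimethyldodeca-2,10-dienoate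
Product: 21 (2E,5R,6R,7S,8R,9S,10E)-6-[(tert-butyldimethylsilyl)oxy]-9-{[(tert-butyldimethylsilyl)oxy]methyl}-8-hydroxy-11-iodo-3,5,7-trimethyldodeca-2,10-dienoic acid
Conditions: LiOH, THF/MeOH/H2O, 40 °C; then 1 M HCl to pH 4
Reagents that add atoms: none
Why: Ester saponification, done here because no base-sensitive ketone or lactone is present yet.

Step 13
Reactants: 21 (2E,5R,6R,7S,8R,9S,10E)-6-[(tert-butyldimethylsilyl)oxy]-9-{[(tert-butyldimethylsilyl)oxy]methyl}-8-hydroxy-11-iodo-3,5,7-trimethyldodeca-2,10-dienoic acid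
Product: 22 (2E,5R,6R,7R,9S,10E)-6-[(tert-butyldimethylsilyl)oxy]-9-{[(tert-butyldimethylsilyl)oxy]methyl}-11-iodo-3,5,7-trimethyl-8-oxododeca-2,10-dienoic acid
Conditions: Dess–Martin periodinane, pyridine, CH2Cl2, 0 °C → rt
Reagents that add atoms: none
Why: Dess–Martin oxidation of the only free alcohol under buffered, non-basic conditions that leave the C7 and C9 centres beside the new ketone untouched.

**West fragment (C18–C24, ring A)**

Step 14
Reactants: 23 3-(trimethylsilyl)prop-2-ynal; 24 (E)-but-2-ene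
Product: 28 (3S,4S)-4-methyl-1-(trimethylsilyl)hex-5-en-1-yn-3-ol, via crotylpotassium 25 (not isolated), via crotylborane 26 (not isolated), via borinate 27 (not isolated)
Conditions: 24, KOt-Bu, n-BuLi, THF, −78 → −45 °C; (−)-Ipc2BOMe, −78 °C; BF3·OEt2; then 23, −78 °C; NaOH, H2O2
Reagents that add atoms: none
Why: Brown asymmetric crotylboration: the (E)-crotylborane carrying the (−)-isopinocampheyl groups (from (+)-α-pinene) reacts through a chair Zimmerman–Traxler transition state to give the anti alcohol, setting C20 and C21 under reagent control.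

Step 15
Reactants: 28 (3S,4S)-4-methyl-1-(trimethylsilyl)hex-5-en-1-yn-3-ol
Product: 29 (3S,4S)-4-methyl-1-(trimethylsilyl)hex-5-en-1-yn-3-yl prop-2-enoate
Conditions: acryloyl chloride, i-Pr2NEt, CH2Cl2, −78 → 0 °C
Reagents that add atoms: acryloyl chloride, C=CC(=O)Cl
Why: Esterification of the secondary alcohol to install the acrylate for ring closure.

Step 16
Reactants: 29 (3S,4S)-4-methyl-1-(trimethylsilyl)hex-5-en-1-yn-3-yl prop-2-enoate
Product: 30 (5S,6S)-5-methyl-6-[(trimethylsilyl)ethynyl]-5,6-dihydro-2H-pyran-2-one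
Conditions: second-generation Grubbs catalyst RuCl2(=CHPh)(H2IMes)(PCy3) (5 mol %), CH2Cl2 (5 mM), 40 °C
Reagents that add atoms: none
Why: Ring-closing metathesis forms ring A from the acrylate and the terminal vinyl group; the anti relationship becomes the trans-5,6 pattern and the silyl-capped alkyne is a spectator.

Step 17
Reactants: 30 (5S,6S)-5-methyl-6-[(trimethylsilyl)ethynyl]-5,6-dihydro-2H-pyran-2-one
Product: 31 (5S,6S)-6-ethynyl-5-methyl-5,6-dihydro-2H-pyran-2-one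
Conditions: Bu4NF, AcOH, THF, 0 °C
Reagents that add atoms: none
Why: Buffered fluoride cleavage of the alkynyl C–Si bond; acetic acid keeps the medium non-basic for the lactone.

Step 18
Reactants: 31 (5S,6S)-6-ethynyl-5-methyl-5,6-dihydro-2H-pyran-2-one
Product: 32 (5S,6S)-5-methyl-6-[(E)-2-(tributylstannyl)ethenyl]-5,6-dihydro-2H-pyran-2-one
Conditions: Bu3SnH, Pd2(dba)3 (1 mol %), (c-C6H11)3P·HBF4 (4 mol %), i-Pr2NEt (8 mol %), CH2Cl2, 0 °C
Reagents that add atoms: tributyltin hydride, CCCC[SnH](CCCC)CCCC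
Why: Palladium-catalysed syn hydrostannation of the terminal alkyne; the bulky phosphine and the branched propargylic carbon direct tin to the terminal carbon, giving the (E)-stannane.

**Middle fragment (C12–C17)**

Step 19
Reactants: 33 (R)-3-bromo-2-methylpropan-1-ol
Product: 34 (R)-(3-bromo-2-methylpropoxy)(tert-butyl)dimethylsilane
Conditions: TBSCl, imidazole, DMF, rt
Reagents that add atoms: tert-butyldimethylsilyl chloride, CC(C)(C)[Si](C)(C)Cl
Why: Silyl protection of the chiral-pool alcohol that supplies C15.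

Step 20
Reactants: 34 (R)-(3-bromo-2-methylpropoxy)(tert-butyl)dimethylsilane
Product: 35 (S)-tert-butyldimethyl[(2-methylpent-4-yn-1-yl)oxy]silane
Conditions: LiC≡CH·H2NCH2CH2NH2, DMSO, rt
Reagents that add atoms: lithium acetylide–ethylenediamine complex, [Li]C#C.NCCN
Why: SN2 alkylation of the acetylide by the primary bromide installs C12–C13; the stereocentre is not involved.

Step 21
Reactants: 35 (S)-tert-butyldimethyl[(2-methylpent-4-yn-1-yl)oxy]silane
Product: 36 (S)-2-methylpent-4-yn-1-ol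
Conditions: camphorsulfonic acid (10 mol %), MeOH, rt
Reagents that add atoms: none
Why: Acid-catalysed methanolysis of the primary silyl ether.

Step 22
Reactants: 36 (S)-2-methylpent-4-yn-1-ol
Product: 37 (S)-2-methylpent-4-ynal
Conditions: Dess–Martin periodinane, CH2Cl2, 0 °C; filtered and used at once
Reagents that add atoms: none
Why: Dess–Martin oxidation under non-basic conditions, with immediate use to avoid epimerisation of the α-methyl aldehyde.

Step 23
Reactants: 37 (S)-2-methylpent-4-ynal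
Product: 38 (2Z,4S)-2-iodo-4-methylhept-2-en-6-yne
Conditions: [Ph3PCH(I)CH3]I, NaN(SiMe3)2, THF, −20 °C; then 37, −78 → −20 °C
Reagents that add atoms: (1-iodoethyl)triphenylphosphonium iodide, CC(I)[P+](c1ccccc1)(c1ccccc1)c1ccccc1.[I-]
Why: Stork–Zhao olefination: the non-stabilised α-iodo ylide gives the (Z)-trisubstituted vinyl iodide kinetically, which fixes the C16=C17 geometry.

**Fragment unions and end game**

Step 24
Reactants: 32 (5S,6S)-5-methyl-6-[(E)-2-(tributylstannyl)ethenyl]-5,6-dihydro-2H-pyran-2-one; 38 (2Z,4S)-2-iodo-4-methylhept-2-en-6-yne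
Product: 39 (5S,6R)-6-[(1E,3Z,5S)-3,5-dimethylocta-1,3-dien-7-yn-1-yl]-5-methyl-5,6-dihydro-2H-pyran-2-one
Conditions: Pd2(dba)3 (5 mol %), AsPh3 (20 mol %), NMP, rt → 40 °C
Reagents that add atoms: none
Why: Stille coupling forms C17–C18 with retention of both alkene geometries; without copper or base the terminal alkyne and the lactone are spectators.

Step 25
Reactants: 39 (5S,6R)-6-[(1E,3Z,5S)-3,5-dimethylocta-1,3-dien-7-yn-1-yl]-5-methyl-5,6-dihydro-2H-pyran-2-one
Product: 40 (5S,6R)-6-[(1E,3Z,5S,7E)-3,5-dimethyl-8-(tributylstannyl)octa-1,3,7-trien-1-yl]-5-methyl-5,6-dihydro-2H-pyran-2-one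
Conditions: Bu3SnH, Pd2(dba)3 (1 mol %), (c-C6H11)3P·HBF4 (4 mol %), i-Pr2NEt (8 mol %), CH2Cl2, 0 °C
Reagents that add atoms: tributyltin hydride, CCCC[SnH](CCCC)CCCC
Why: Palladium-catalysed syn hydrostannation, selective for the terminal alkyne over the diene and enoate, gives the (E)-stannane at C12.

Step 26
Reactants: 22 (2E,5R,6R,7R,9S,10E)-6-[(tert-butyldimethylsilyl)oxy]-9-{[(tert-butyldimethylsilyl)oxy]methyl}-11-iodo-3,5,7-trimethyl-8-oxododeca-2,10-dienoic acid; 40 (5S,6R)-6-[(1E,3Z,5S,7E)-3,5-dimethyl-8-(tributylstannyl)octa-1,3,7-trien-1-yl]-5-methyl-5,6-dihydro-2H-pyran-2-one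
Product: 41 (2E,5R,6R,7R,9S,10E,12E,15S,16Z,18E)-6-[(tert-butyldimethylsilyl)oxy]-9-{[(tert-butyldimethylsilyl)oxy]methyl}-3,5,7,11,15,17-hexamethyl-19-[(2R,3S)-3-methyl-6-oxo-3,6-dihydro-2H-pyran-2-yl]-8-oxononadeca-2,10,12,16,18-pentaenoic acid
Conditions: Pd2(dba)3 (10 mol %), AsPh3 (40 mol %), NMP, rt → 35 °C
Reagents that add atoms: none
Why: Stille coupling forms the C11–C12 bond of the (10E,12E)-diene with retention on both partners under neutral conditions that tolerate the free acid, the epimerisable C9 centre and the lactone.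

Step 27
Reactants: 41 (2E,5R,6R,7R,9S,10E,12E,15S,16Z,18E)-6-[(tert-butyldimethylsilyl)oxy]-9-{[(tert-butyldimethylsilyl)oxy]methyl}-3,5,7,11,15,17-hexamethyl-19-[(2R,3S)-3-methyl-6-oxo-3,6-dihydro-2H-pyran-2-yl]-8-oxononadeca-2,10,12,16,18-pentaenoic acid
Product: 42 (2E,5R,6R,7R,9S,10E,12E,15S,16Z,18E)-6-hydroxy-9-(hydroxymethyl)-3,5,7,11,15,17-hexamethyl-19-[(2R,3S)-3-methyl-6-oxo-3,6-dihydro-2H-pyran-2-yl]-8-oxononadeca-2,10,12,16,18-pentaenoic acid (target)
Conditions: HF·pyridine, pyridine, THF, 0 °C → rt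
Reagents that add atoms: none
Why: Buffered fluoride desilylation removes both silyl ethers under mildly acidic conditions that avoid retro-aldol, β-elimination and C9 epimerisation of the hydroxy ketone.

## Compound list

1 | propanoyl chloride | CCC(Cl)=O | starting material
2 | (S)-4-benzyl-3-propanoyl-1,3-oxazolidin-2-one | CCC(=O)N1[C@@H](Cc2ccccc2)COC1=O | intermediate
3 | methacrolein (2-methylprop-2-enal) | CC(=C)C=O | starting material
4 | (S)-4-benzyl-3-[(2R,3S)-2,4-dimethyl-3-(trimethylsilyloxy)pent-4-enoyl]-1,3-oxazolidin-2-one | O=C([C@H](C)[C@H](O[Si](C)(C)C)C(C)=C)N1[C@@H](Cc2ccccc2)COC1=O | intermediate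
5 | (S)-4-benzyl-3-[(2R,3S)-3-hydroxy-2,4-dimethylpent-4-enoyl]-1,3-oxazolidin-2-one | O=C([C@H](C)[C@H](O)C(C)=C)N1[C@@H](Cc2ccccc2)COC1=O | intermediate
6 | (S)-4-benzyl-3-[(2R,3S)-3-[(tert-butyldimethylsilyl)oxy]-2,4-dimethylpent-4-enoyl]-1,3-oxazolidin-2-one | O=C([C@H](C)[C@H](O[Si](C)(C)C(C)(C)C)C(C)=C)N1[C@@H](Cc2ccccc2)COC1=O | intermediate
7 | (2S,3S)-3-[(tert-butyldimethylsilyl)oxy]-2,4-dimethylpent-4-en-1-ol | OC[C@H](C)[C@H](O[Si](C)(C)C(C)(C)C)C(C)=C | intermediate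
8 | glycolaldehyde dimer (1,4-dioxane-2,5-diol) | OC1COC(O)CO1 | starting material
9 | prop-1-yn-1-ylmagnesium bromide | CC#C[Mg]Br | starting material
10 | rac-pent-3-yne-1,2-diol | CC#CC(O)CO | intermediate
11 | rac-4-(prop-1-yn-1-yl)-1,3-dioxolan-2-one | CC#CC1COC(=O)O1 | intermediate
12 | (2R,3S)-3-[(tert-butyldimethylsilyl)oxy]-2,4-dimethylpent-4-enal | O=C[C@H](C)[C@H](O[Si](C)(C)C(C)(C)C)C(C)=C | intermediate
13 | (2S,3R,4S,5S)-5-[(tert-butyldimethylsilyl)oxy]-4,6-dimethyl-2-(prop-1-yn-1-yl)hept-6-ene-1,3-diol | CC#C[C@@H](CO)[C@@H](O)[C@H](C)[C@H](O[Si](C)(C)C(C)(C)C)C(C)=C | intermediate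
14 | (2S,3R,4S,5S)-1,5-bis[(tert-butyldimethylsilyl)oxy]-4,6-dimethyl-2-(prop-1-yn-1-yl)hept-6-en-3-ol | CC#C[C@@H](CO[Si](C)(C)C(C)(C)C)[C@@H](O)[C@H](C)[C@H](O[Si](C)(C)C(C)(C)C)C(C)=C | intermediate
15 | methyl acetoacetate | CC(=O)CC(=O)OC | starting material
16 | methyl (2E)-3-{[(trifluoromethyl)sulfonyl]oxy}but-2-enoate | C/C(OS(=O)(=O)C(F)(F)F)=C\C(=O)OC | intermediate
17 | 9-{(2R,3R,4S,5R,6S)-3-[(tert-butyldimethylsilyl)oxy]-6-{[(tert-butyldimethylsilyl)oxy]methyl}-5-hydroxy-2,4-dimethylnon-7-yn-1-yl}-9-borabicyclo[3.3.1]nonane | CC#C[C@@H](CO[Si](C)(C)C(C)(C)C)[C@@H](O)[C@H](C)[C@H](O[Si](C)(C)C(C)(C)C)[C@H](C)CB1C2CCCC1CCC2 | intermediate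
18 | methyl (2E,5R,6R,7S,8R,9S)-6-[(tert-butyldimethylsilyl)oxy]-9-{[(tert-butyldimethylsilyl)oxy]methyl}-8-hydroxy-3,5,7-trimethyldodec-2-en-10-ynoate | CC#C[C@@H](CO[Si](C)(C)C(C)(C)C)[C@@H](O)[C@H](C)[C@H](O[Si](C)(C)C(C)(C)C)[C@H](C)C/C(C)=C/C(=O)OC | intermediate
19 | C11 alkenyl-Zr(Cl)Cp2 species of 18 (E; the C8 oxygen is also bound to Zr(Cl)Cp2) | Cl[Zr](C1C=CC=C1)(C1C=CC=C1)/C(C)=C/[C@@H](CO[Si](C)(C)C(C)(C)C)[C@@H](O[Zr](Cl)(C1C=CC=C1)C1C=CC=C1)[C@H](C)[C@H](O[Si](C)(C)C(C)(C)C)[C@H](C)C/C(C)=C/C(=O)OC | intermediate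
20 | methyl (2E,5R,6R,7S,8R,9S,10E)-6-[(tert-butyldimethylsilyl)oxy]-9-{[(tert-butyldimethylsilyl)oxy]methyl}-8-hydroxy-11-iodo-3,5,7-trimethyldodeca-2,10-dienoate | I/C(C)=C/[C@@H](CO[Si](C)(C)C(C)(C)C)[C@@H](O)[C@H](C)[C@H](O[Si](C)(C)C(C)(C)C)[C@H](C)C/C(C)=C/C(=O)OC | intermediate
21 | (2E,5R,6R,7S,8R,9S,10E)-6-[(tert-butyldimethylsilyl)oxy]-9-{[(tert-butyldimethylsilyl)oxy]methyl}-8-hydroxy-11-iodo-3,5,7-trimethyldodeca-2,10-dienoic acid | I/C(C)=C/[C@@H](CO[Si](C)(C)C(C)(C)C)[C@@H](O)[C@H](C)[C@H](O[Si](C)(C)C(C)(C)C)[C@H](C)C/C(C)=C/C(=O)O | intermediate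
22 | (2E,5R,6R,7R,9S,10E)-6-[(tert-butyldimethylsilyl)oxy]-9-{[(tert-butyldimethylsilyl)oxy]methyl}-11-iodo-3,5,7-trimethyl-8-oxododeca-2,10-dienoic acid | I/C(C)=C/[C@@H](CO[Si](C)(C)C(C)(C)C)C(=O)[C@H](C)[C@H](O[Si](C)(C)C(C)(C)C)[C@H](C)C/C(C)=C/C(=O)O | intermediate
23 | 3-(trimethylsilyl)prop-2-ynal | C[Si](C)(C)C#CC=O | starting material
24 | (E)-but-2-ene | C/C=C/C | starting material
25 | (E)-but-2-en-1-ylpotassium | C/C=C/C[K] | intermediate
26 | (E)-but-2-en-1-ylbis[(−)-isopinocampheyl]borane (isopinocampheyl groups from (+)-α-pinene) | C/C=C/CB([C@@H]1C[C@@H]2C[C@@H](C2(C)C)[C@H]1C)[C@@H]1C[C@@H]2C[C@@H](C2(C)C)[C@H]1C | intermediate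
27 | (3S,4S)-4-methyl-1-(trimethylsilyl)hex-5-en-1-yn-3-yl bis[(−)-isopinocampheyl]borinate | C[Si](C)(C)C#C[C@H]([C@@H](C)C=C)OB([C@@H]1C[C@@H]2C[C@@H](C2(C)C)[C@H]1C)[C@@H]1C[C@@H]2C[C@@H](C2(C)C)[C@H]1C | intermediate
28 | (3S,4S)-4-methyl-1-(trimethylsilyl)hex-5-en-1-yn-3-ol | C[Si](C)(C)C#C[C@H]([C@@H](C)C=C)O | intermediate
29 | (3S,4S)-4-methyl-1-(trimethylsilyl)hex-5-en-1-yn-3-yl prop-2-enoate | C[Si](C)(C)C#C[C@H]([C@@H](C)C=C)OC(=O)C=C | intermediate
30 | (5S,6S)-5-methyl-6-[(trimethylsilyl)ethynyl]-5,6-dihydro-2H-pyran-2-one | C[Si](C)(C)C#C[C@H]1OC(=O)C=C[C@@H]1C | intermediate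
31 | (5S,6S)-6-ethynyl-5-methyl-5,6-dihydro-2H-pyran-2-one | C#C[C@H]1OC(=O)C=C[C@@H]1C | intermediate
32 | (5S,6S)-5-methyl-6-[(E)-2-(tributylstannyl)ethenyl]-5,6-dihydro-2H-pyran-2-one | CCCC[Sn](CCCC)(CCCC)/C=C/[C@H]1OC(=O)C=C[C@@H]1C | intermediate
33 | (R)-3-bromo-2-methylpropan-1-ol | OC[C@@H](C)CBr | starting material
34 | (R)-(3-bromo-2-methylpropoxy)(tert-butyl)dimethylsilane | CC(C)(C)[Si](C)(C)OC[C@@H](C)CBr | intermediate
35 | (S)-tert-butyldimethyl[(2-methylpent-4-yn-1-yl)oxy]silane | CC(C)(C)[Si](C)(C)OC[C@@H](C)CC#C | intermediate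
36 | (S)-2-methylpent-4-yn-1-ol | OC[C@@H](C)CC#C | intermediate
37 | (S)-2-methylpent-4-ynal | O=C[C@@H](C)CC#C | intermediate
38 | (2Z,4S)-2-iodo-4-methylhept-2-en-6-yne | C/C(I)=C/[C@@H](C)CC#C | intermediate
39 | (5S,6R)-6-[(1E,3Z,5S)-3,5-dimethylocta-1,3-dien-7-yn-1-yl]-5-methyl-5,6-dihydro-2H-pyran-2-one | CC(=C/[C@@H](C)CC#C)/C=C/[C@H]1OC(=O)C=C[C@@H]1C | intermediate
40 | (5S,6R)-6-[(1E,3Z,5S,7E)-3,5-dimethyl-8-(tributylstannyl)octa-1,3,7-trien-1-yl]-5-methyl-5,6-dihydro-2H-pyran-2-one | CC(=C/[C@@H](C)C/C=C/[Sn](CCCC)(CCCC)CCCC)/C=C/[C@H]1OC(=O)C=C[C@@H]1C | intermediate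
41 | (2E,5R,6R,7R,9S,10E,12E,15S,16Z,18E)-6-[(tert-butyldimethylsilyl)oxy]-9-{[(tert-butyldimethylsilyl)oxy]methyl}-3,5,7,11,15,17-hexamethyl-19-[(2R,3S)-3-methyl-6-oxo-3,6-dihydro-2H-pyran-2-yl]-8-oxononadeca-2,10,12,16,18-pentaenoic acid | CC(=C/[C@@H](C)C/C=C/C(C)=C/[C@@H](CO[Si](C)(C)C(C)(C)C)C(=O)[C@H](C)[C@H](O[Si](C)(C)C(C)(C)C)[C@H](C)C/C(C)=C/C(=O)O)/C=C/[C@H]1OC(=O)C=C[C@@H]1C | intermediate
42 | (2E,5R,6R,7R,9S,10E,12E,15S,16Z,18E)-6-hydroxy-9-(hydroxymethyl)-3,5,7,11,15,17-hexamethyl-19-[(2R,3S)-3-methyl-6-oxo-3,6-dihydro-2H-pyran-2-yl]-8-oxononadeca-2,10,12,16,18-pentaenoic acid | CC(=C/[C@@H](C)C/C=C/C(C)=C/[C@@H](CO)C(=O)[C@H](C)[C@H](O)[C@H](C)C/C(C)=C/C(=O)O)/C=C/[C@H]1OC(=O)C=C[C@@H]1C | target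

## Step count and risks

Total step count: 27.
Longest linear sequence: 12 steps (1, 2, 3, 4, 7, 8, 10, 11, 12, 13, 26, 27).

The three steps most likely to fail are steps 7, 11 and 23.

**Step 7 (the proposed new iridium-catalysed (hydroxymethyl)propargylation).** The allenyl–iridium alkoxide may undergo β-oxygen elimination or cyclise, the new primary alcohol of 13 may react a second time, or enantiocontrol at C9 may be poor. The fallback uses known stoichiometric allenylboronate chemistry; it sets out from 7 (and from diol 10) and comes back at 14.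
- Diol 10 is silylated at the primary hydroxyl (TBSCl, imidazole) to give racemic 1-[(tert-butyldimethylsilyl)oxy]pent-3-yn-2-ol F1.
- Dess–Martin oxidation gives 1-[(tert-butyldimethylsilyl)oxy]pent-3-yn-2-one F2.
- Noyori transfer hydrogenation (RuCl[(S,S)-TsDPEN](p-cymene), i-PrOH) gives (R)-1-[(tert-butyldimethylsilyl)oxy]pent-3-yn-2-ol F3.
- ClCO2Me and pyridine give methyl (R)-1-[(tert-butyldimethylsilyl)oxy]pent-3-yn-2-yl carbonate F4.
- Copper-catalysed anti-SN2′ borylation (CuOt-Bu, Xantphos, B2pin2, THF) transfers the central chirality into the axially chiral allenylboronate 2-{5-[(tert-butyldimethylsilyl)oxy]penta-2,3-dien-2-yl}-4,4,5,5-tetramethyl-1,3,2-dioxaborolane F5.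
- Alcohol 7 is oxidised with Dess–Martin periodinane to aldehyde 12, here isolated, and 12 is heated with F5 (toluene, 50 °C). The closed six-membered syn-SE2′ transition state delivers the C9 configuration by overall inversion relative to F4 and gives 14 directly, with the primary silyl ether already in place.

**Step 11 (hydrozirconation–iodination beside a methyl ester).** Excess Cp2Zr(H)Cl could attack the ester, or regiocontrol could be incomplete. The fallback reverses the polarity of the C11–C12 coupling; it sets out from 18 (and uses 40) and comes back at 41.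
- Ester 18 is saponified (LiOH) to (2E,5R,6R,7S,8R,9S)-6-[(tert-butyldimethylsilyl)oxy]-9-{[(tert-butyldimethylsilyl)oxy]methyl}-8-hydroxy-3,5,7-trimethyldodec-2-en-10-ynoic acid F6.
- Stannane 40 is iododestannylated (I2, CH2Cl2, −40 °C) to (5S,6R)-6-[(1E,3Z,5S,7E)-8-iodo-3,5-dimethylocta-1,3,7-trien-1-yl]-5-methyl-5,6-dihydro-2H-pyran-2-one F7.
- F6 is hydroborated with (c-C6H11)2BH (3.3 equiv; syn addition, boron on the methyl-bearing carbon for steric reasons) to the alkenyl(dicyclohexyl)borane F8, which is not isolated.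
- F8 is coupled with F7 under Suzuki–Miyaura conditions (Pd(PPh3)4, TlOEt, THF/H2O, rt, short reaction time) to give the C8 alcohol of 41, (2E,5R,6R,7S,8R,9S,10E,12E,15S,16Z,18E)-6-[(tert-butyldimethylsilyl)oxy]-9-{[(tert-butyldimethylsilyl)oxy]methyl}-8-hydroxy-3,5,7,11,15,17-hexamethyl-19-[(2R,3S)-3-methyl-6-oxo-3,6-dihydro-2H-pyran-2-yl]nonadeca-2,10,12,16,18-pentaenoic acid F9.
- Dess–Martin oxidation of F9 gives 41.

**Step 23 (Stork–Zhao olefination of an epimerisable α-methyl aldehyde).** Yield and Z/E ratio are typically moderate. The fallback builds the (Z)-trisubstituted halide by stereoselective cross-coupling; it sets out from 37 and comes back at 39.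
- Corey–Fuchs dibromo-olefination of 37 (CBr4, PPh3, CH2Cl2, 0 °C) gives (3S)-1,1-dibromo-3-methylhex-1-en-5-yne F10.
- trans-Selective Negishi monomethylation (MeZnCl, PdCl2(DPEphos), THF, rt) replaces the bromine trans to the chain and gives (2Z,4S)-2-bromo-4-methylhept-2-en-6-yne F11.
- Stille coupling of F11 with stannane 32 (Pd[P(t-Bu)3]2, CsF, NMP, 45 °C) gives 39.

## Further compounds

F1 | step 7 | rac-1-[(tert-butyldimethylsilyl)oxy]pent-3-yn-2-ol | CC#CC(O)CO[Si](C)(C)C(C)(C)C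
F2 | step 7 | 1-[(tert-butyldimethylsilyl)oxy]pent-3-yn-2-one | CC#CC(=O)CO[Si](C)(C)C(C)(C)C
F3 | step 7 | (R)-1-[(tert-butyldimethylsilyl)oxy]pent-3-yn-2-ol | CC#C[C@H](CO[Si](C)(C)C(C)(C)C)O
F4 | step 7 | methyl (R)-1-[(tert-butyldimethylsilyl)oxy]pent-3-yn-2-yl carbonate | CC#C[C@H](CO[Si](C)(C)C(C)(C)C)OC(=O)OC
F5 | step 7 | 2-{5-[(tert-butyldimethylsilyl)oxy]penta-2,3-dien-2-yl}-4,4,5,5-tetramethyl-1,3,2-dioxaborolane (axial configuration as in the SMILES) | CC(B1OC(C)(C)C(C)(C)O1)=[C@@]=C([H])CO[Si](C)(C)C(C)(C)C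
F6 | step 11 | (2E,5R,6R,7S,8R,9S)-6-[(tert-butyldimethylsilyl)oxy]-9-{[(tert-butyldimethylsilyl)oxy]methyl}-8-hydroxy-3,5,7-trimethyldodec-2-en-10-ynoic acid | CC#C[C@@H](CO[Si](C)(C)C(C)(C)C)[C@@H](O)[C@H](C)[C@H](O[Si](C)(C)C(C)(C)C)[C@H](C)C/C(C)=C/C(=O)O
F7 | step 11 | (5S,6R)-6-[(1E,3Z,5S,7E)-8-iodo-3,5-dimethylocta-1,3,7-trien-1-yl]-5-methyl-5,6-dihydro-2H-pyran-2-one | CC(=C/[C@@H](C)C/C=C/I)/C=C/[C@H]1OC(=O)C=C[C@@H]1C
F8 | step 11 | (E)-C11 alkenyl(dicyclohexyl)borane of F6 (drawn with free OH and CO2H) | C/C(B(C1CCCCC1)C1CCCCC1)=C\[C@@H](CO[Si](C)(C)C(C)(C)C)[C@@H](O)[C@H](C)[C@H](O[Si](C)(C)C(C)(C)C)[C@H](C)C/C(C)=C/C(=O)O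
F9 | step 11 | (2E,5R,6R,7S,8R,9S,10E,12E,15S,16Z,18E)-6-[(tert-butyldimethylsilyl)oxy]-9-{[(tert-butyldimethylsilyl)oxy]methyl}-8-hydroxy-3,5,7,11,15,17-hexamethyl-19-[(2R,3S)-3-methyl-6-oxo-3,6-dihydro-2H-pyran-2-yl]nonadeca-2,10,12,16,18-pentaenoic acid | CC(=C/[C@@H](C)C/C=C/C(C)=C/[C@@H](CO[Si](C)(C)C(C)(C)C)[C@@H](O)[C@H](C)[C@H](O[Si](C)(C)C(C)(C)C)[C@H](C)C/C(C)=C/C(=O)O)/C=C/[C@H]1OC(=O)C=C[C@@H]1C
F10 | step 23 | (3S)-1,1-dibromo-3-methylhex-1-en-5-yne | BrC(Br)=C[C@@H](C)CC#C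
F11 | step 23 | (2Z,4S)-2-bromo-4-methylhept-2-en-6-yne | C/C(Br)=C/[C@@H](C)CC#C
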